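The route rests on cutting the bond between C2 of the (Z)-but-2-enoate (sarracinate) unit and its oxymethylene carbon. The key step exploits the trisubstituted C2=C3 alkene, in which H-3 stands cis to that CH2: this is the imprint of a syn H–metal addition across an alkyne. The precursor is therefore the (S)-1-(3,4,5-trimethoxyphenyl)allyl ester of but-2-ynoic acid. Conjugate hydroalumination and C-alkylation of the resulting α-alumino enoate with iodomethyl tiglate in the same flask should form the C–C bond, fix the Z geometry and complete the target in one operation. The carbinol stereocentre is taken from a lipase resolution.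

Key step: step 6

Remark on the chemistry: the target is read as S at the carbinol carbon, Z at the 2-(acyloxymethyl)but-2-enoate (CH3 cis to the ester C=O) and E in the 2-methylbut-2-enoate (tiglate) unit.

Step 1
Reactants: 1 3,4,5-trimethoxybenzaldehyde
Product: 2 rac-1-(3,4,5-trimethoxyphenyl)prop-2-en-1-ol
Conditions: CH2=CHMgBr, THF, 0 °C; then H2O
Reagents that add atoms: vinylmagnesium bromide C=C[Mg]Br
Why: Grignard 1,2-addition to an aromatic aldehyde without α-hydrogens should give the racemic secondary allylic alcohol cleanly.

Step 2
Reactants: 2 rac-1-(3,4,5-trimethoxyphenyl)prop-2-en-1-ol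
Product: 3 (S)-1-(3,4,5-trimethoxyphenyl)prop-2-en-1-ol
Conditions: Novozym 435 (CAL-B), vinyl acetate, MTBE, 30 °C, to just past half conversion
Reagents that add atoms: none
Why: In this lipase kinetic resolution by irreversible transesterification, CAL-B should acylate the R enantiomer (aryl as large, vinyl as medium substituent) and leave the S alcohol, which is separated from the acetate by chromatography.

Step 3
Reactants: 3 (S)-1-(3,4,5-trimethoxyphenyl)prop-2-en-1-ol; 4 but-2-ynoic acid
Product: 5 (S)-1-(3,4,5-trimethoxyphenyl)prop-2-en-1-yl but-2-ynoate
Conditions: DCC, DMAP (cat.), CH2Cl2, −20 to 0 °C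
Reagents that add atoms: none
Why: Steglich esterification acylates the oxygen under neutral, cold conditions, so the C–O bond of the ionisable benzylic/allylic carbinol is not broken and the S configuration is retained.

Step 4
Reactants: 6 tiglic acid, (E)-2-methylbut-2-enoic acid
Product: 7 chloromethyl (E)-2-methylbut-2-enoate (chloromethyl tiglate)
Conditions: ClCH2OSO2Cl, NaHCO3, Bu4NHSO4 (cat.), CH2Cl2/H2O, rt
Reagents that add atoms: chloromethyl chlorosulfate ClCOS(=O)(=O)Cl
Why: Phase-transfer O-alkylation of the carboxylate at the CH2 carbon displaces chlorosulfate, the better leaving group, and leaves the E alkene untouched.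

Step 5
Reactants: 7 chloromethyl tiglate
Product: 8 iodomethyl (E)-2-methylbut-2-enoate (iodomethyl tiglate)
Conditions: NaI, acetone, rt, dark; used without storage
Reagents that add atoms: sodium iodide [Na+].[I-]
Why: Finkelstein reaction at the oxygen-activated CH2–Cl carbon, driven by precipitation of NaCl, should give the more reactive iodide.

Step 6
Reactants: 5 (S)-1-(3,4,5-trimethoxyphenyl)prop-2-en-1-yl but-2-ynoate; 8 iodomethyl tiglate
Product: 10 (S)-1-(3,4,5-trimethoxyphenyl)prop-2-en-1-yl (Z)-2-{[(E)-2-methylbut-2-enoyloxy]methyl}but-2-enoate (CNP0203602.1), via vinylalane 9 (not isolated)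
Conditions: DIBAL-H (1.05 equiv), HMPA, THF, 0 °C; then 8, CuBr·SMe2 (10 mol%), 0 °C to rt; aq. Rochelle salt/Na2S2O3
Reagents that add atoms: diisobutylaluminium hydride CC(C)C[AlH]CC(C)C (gives H-3 of 10 and the Al(iBu)2 group of intermediate 9 only)
Why: Proposed new method: the HMPA-complexed hydride adds to C3 and aluminium to C2 of the ynoate in a syn conjugate hydroalumination, and the α-alumino enoate 9 (in equilibrium with its aluminium allenolate) is then C-alkylated at C2, after Al-to-Cu exchange, by the oxygen-activated CH2–I carbon of 8. The closest known reaction type is vinylalumination (conjugate hydroalumination of 2-alkynoates and trapping of the α-alumino enoate with aldehydes) together with the Cu-catalysed coupling of alkenylalanes with reactive halides; an acyloxymethyl iodide has not been shown as the electrophile. No ring is closed and no stereocentre is formed, and the carbinol centre lies outside the reacting π system. The alkene geometry is controlled by the syn addition with retention at the C–metal bond, and the allenolate path leads to the same result because the electrophile enters in the plane of the C3 substituents on the side of H, so CH2 ends cis to H-3 and CH3 cis to the ester carbonyl (Z). The step needs 1,4- over 1,2-reduction of the ester, secured by the soft amide-complexed hydride at 0 °C, and C-alkylation at CH2–I over acyl attack or O-alkylation, secured by the soft copper-bound carbon nucleophile and the hindered conjugated tiglate carbonyl.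

Compound list
1 | 3,4,5-trimethoxybenzaldehyde | O=Cc1cc(OC)c(OC)c(OC)c1 | starting material
2 | rac-1-(3,4,5-trimethoxyphenyl)prop-2-en-1-ol | C=CC(O)c1cc(OC)c(OC)c(OC)c1 | intermediate
3 | (S)-1-(3,4,5-trimethoxyphenyl)prop-2-en-1-ol | C=C[C@H](O)c1cc(OC)c(OC)c(OC)c1 | intermediate
4 | but-2-ynoic acid | CC#CC(=O)O | starting material
5 | (S)-1-(3,4,5-trimethoxyphenyl)prop-2-en-1-yl but-2-ynoate | C=C[C@H](OC(=O)C#CC)c1cc(OC)c(OC)c(OC)c1 | intermediate
6 | tiglic acid, (E)-2-methylbut-2-enoic acid | C/C=C(\C)C(=O)O | starting material
7 | chloromethyl (E)-2-methylbut-2-enoate | C/C=C(\C)C(=O)OCCl | intermediate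
8 | iodomethyl (E)-2-methylbut-2-enoate | C/C=C(\C)C(=O)OCI | intermediate
9 | (S)-1-(3,4,5-trimethoxyphenyl)prop-2-en-1-yl (E)-2-(diisobutylalumanyl)but-2-enoate, CH3 cis to the ester C=O | C=C[C@H](OC(=O)/C(=C\C)[Al](CC(C)C)CC(C)C)c1cc(OC)c(OC)c(OC)c1 | intermediate
10 | (S)-1-(3,4,5-trimethoxyphenyl)prop-2-en-1-yl (Z)-2-{[(E)-2-methylbut-2-enoyloxy]methyl}but-2-enoate | C=C[C@H](OC(=O)/C(=C\C)COC(=O)/C(C)=C/C)c1cc(OC)c(OC)c(OC)c1 | target

Total step count: 6. Longest linear sequence: 4 steps (steps 1, 2, 3 and 6); steps 4 and 5 prepare the second fragment.

Steps most likely to fail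

Step 6 (Proposed new method). The α-alumino enoate may alkylate too slowly at carbon, so that O-alkylation of the allenolate or acyl attack on the tiglate competes. The allyl allenolate may also undergo a [3,3] shift, and the aluminium iodide formed may ionise the benzylic/allylic ester, with loss of configuration. The fallback uses known chemistry, sets out from 5 and comes back at 10. Compound 5 is hydroaluminated as in step 6 and the vinylalane is trapped with monomeric formaldehyde (vinylalumination of an aldehyde, the same Z outcome) to give (S)-1-(3,4,5-trimethoxyphenyl)prop-2-en-1-yl (Z)-2-(hydroxymethyl)but-2-enoate F1. Its primary hydroxyl is then esterified with tiglic acid 6 (EDC, DMAP cat., CH2Cl2, 0 °C) to give 10.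

Step 3. The carbodiimide-activated ynoic acid may be consumed by conjugate addition of DMAP, by oligomerisation or by isomerisation to the allenoate before it acylates the hindered carbinol. The fallback forms the C(sp)–C(=O) bond instead of the acyl–O bond; it sets out from 3 and comes back at 5. Alcohol 3 is treated with 1,1'-carbonyldiimidazole (CH2Cl2, 0 °C) to give (S)-1-(3,4,5-trimethoxyphenyl)prop-2-en-1-yl 1H-imidazole-1-carboxylate F2. This is acylated onto 1-propynylmagnesium bromide (THF, −78 °C), with displacement of imidazole, to give 5.

Step 2. The resolution may stop short of full enantiopurity through insufficient enantiomer discrimination by the lipase, and it discards half of the material by design. The fallback sets the centre by asymmetric synthesis; it sets out from 1 and comes back at 3. Divinylzinc (from ZnCl2 and vinylmagnesium bromide, magnesium salts sequestered) is added to 1 under catalysis by (−)-MIB, the amino alcohol ligand enantiomer that directs Si-face addition. This should give 3 directly, and the detour makes no new compound (F0).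

Further compounds
F1 | step 6 | (S)-1-(3,4,5-trimethoxyphenyl)prop-2-en-1-yl (Z)-2-(hydroxymethyl)but-2-enoate | C=C[C@H](OC(=O)/C(=C\C)CO)c1cc(OC)c(OC)c(OC)c1
F2 | step 3 | (S)-1-(3,4,5-trimethoxyphenyl)prop-2-en-1-yl 1H-imidazole-1-carboxylate | C=C[C@H](OC(=O)n1ccnc1)c1cc(OC)c(OC)c(OC)c1
F0 | step 2 | none | none
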